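The plan cuts the C7–C8 bond of the ten-membered carbocycle (germacrane numbering). A C8 carbinol next to C7 of the α-methylene-γ-lactone ring (C11=C13) is the retron of a γ-selective allylmetal addition. The precursor is therefore an open-chain dialdehyde that already carries the γ-lactone as a 3-(bromomethyl)butenolide (C7=C11, C13–Br). One CrCl2-mediated operation closes the carbocycle and sets C7 and C8. It also moves the butenolide alkene into the exo-methylene position and leaves C8–OH free for the methacrylate. The precursor comes from three small pieces by B-alkyl Suzuki coupling (C3–C4), esterification and ring-closing metathesis. C6 stems from a catalytic asymmetric alkynylation and C9 from (R)-glyceraldehyde acetonide.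

Key step: step 10

Remark on numbering: C1=C10 bears the C14 aldehyde and C4=C5 bears C15H2OH. C6–O is the lactone oxygen, and C7 is the fusion carbon bearing C11(=C13)–C12(=O). C8 carries the methacrylate and C9 the acetate. The target is 6R,7S,8R,9S with C3 cis to C6 and C2 cis to C9. Descriptors at C6 and C7 change along the route only through CIP ranking. TBDPS = tert-butyldiphenylsilyl.

Assumption: the (R)-BINOL–titanium catalyst is taken to deliver the alkynyl group to acrolein in the same facial sense as to aromatic and other α,β-unsaturated aldehydes; should the opposite sense be found, (S)-BINOL is used.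

Step 1
Reactants: 1 tert-butyl(diphenyl)(prop-2-yn-1-yloxy)silane; 2 acrolein
Product: 4 (3S)-6-[(tert-butyldiphenylsilyl)oxy]hex-1-en-4-yn-3-ol, via ethyl(alkynyl)zinc 3 (not isolated)
Conditions: Et2Zn, Cy2NH (5 mol %), (R)-BINOL (40 mol %), Et2O, rt; then Ti(OiPr)4 (50 mol %), 2, rt; aq NH4Cl
Reagents that add atoms: none
Why: Catalytic asymmetric alkynylzinc addition to an aldehyde (BINOL–Ti(OiPr)4 type, established for acrolein and other enals); the chiral titanium complex shields one face of acrolein, so 3 sets C6 in the spatial arrangement of the target (S here because alkynyl outranks vinyl).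

Step 2
Reactants: 4 (3S)-enynol
Product: 6 (3S,4Z)-6-[(tert-butyldiphenylsilyl)oxy]-5-iodohexa-1,4-dien-3-ol, via cyclic vinylalanate 5 (not isolated)
Conditions: NaAlH2(OCH2CH2OMe)2 (Red-Al), THF, −20 to 0 °C; then I2, THF, −78 °C
Reagents that add atoms: iodine, SMILES II
Why: Hydroxyl-directed trans-hydroalumination of a propargylic alcohol followed by iodinolysis; the alkoxide delivers hydride to C5 and holds aluminium on C4 in the five-membered alanate 5, so iodine ends up cis to C6 and C15 trans to C6, and the low temperature keeps the β-silyloxy group from being eliminated.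

Step 3
Reactants: 7 (triphenylphosphoranylidene)acetaldehyde; 2 acrolein
Product: 9 (2Z)-2-bromopenta-2,4-dienal, via bromo ylide 8 (not isolated)
Conditions: NBS, CH2Cl2, −20 °C; then 2 (excess), CH2Cl2, rt to 40 °C; solution carried on directly
Reagents that add atoms: N-bromosuccinimide, SMILES O=C1CCC(=O)N1Br
Why: One-flask halogenation of a stabilised ylide and Wittig olefination; the carbonyl-stabilised bromo ylide 8 places the formyl group (C14) trans to the vinyl residue (C2), which is the C1=C10 geometry of the target, and excess acrolein limits a second olefination.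

Step 4
Reactants: 9 (2Z)-2-bromopenta-2,4-dienal
Product: 10 (2Z)-2-bromo-1,1-dimethoxypenta-2,4-diene
Conditions: HC(OMe)3, PPTS (cat.), MeOH, rt
Reagents that add atoms: trimethyl orthoformate, SMILES COC(OC)OC
Why: Acid-catalysed acetalisation with an orthoformate as water scavenger masks C14 for the lithiation and hydroboration to come and leaves the alkene geometry untouched.

Step 5
Reactants: 10 bromodiene acetal; 11 (4R)-2,2-dimethyl-1,3-dioxolane-4-carbaldehyde
Product: 14 (1S,2E)-2-(dimethoxymethyl)-1-[(4R)-2,2-dimethyl-1,3-dioxolan-4-yl]penta-2,4-dien-1-yl acetate, via dienyllithium 12 (not isolated), via lithium alkoxide 13 (not isolated)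
Conditions: t-BuLi (2 equiv), Et2O, −78 °C; 11, −78 °C; Ac2O, −78 to 0 °C
Reagents that add atoms: acetic anhydride, SMILES CC(=O)OC(C)=O
Why: Bromine–lithium exchange with retention of alkene geometry, 1,2-addition and in situ O-acetylation; the non-chelating lithium reagent should attack 11 in the Felkin–Anh sense to give the 8,9-anti adduct and hence 9S, and the minor syn epimer is to be removed by chromatography.

Step 6
Reactants: 14 dienyl acetate; 6 alkenyl iodide
Product: 16 open-chain C6 alcohol (6S,8R,9S; C3 cis to C6; C2 cis to C9), via B-alkyl-9-BBN borane 15 (not isolated)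
Conditions: 9-BBN, THF, 0 °C to rt; aq K3PO4; then 6, Pd(dppf)Cl2 (5 mol %), AsPh3, DMF, rt
Reagents that add atoms: none
Why: Chemoselective hydroboration of the monosubstituted end of the 1,3-diene (boron on C3) and B-alkyl Suzuki–Miyaura coupling with retention at the alkenyl iodide form C3–C4; oxidative addition to the iodide is expected to outrun ionisation of the hindered allylic acetate, residual 9-BBN is quenched by the aqueous base before 6 is added, and the free C6–OH is tolerated.

Step 7
Reactants: 16 open-chain C6 alcohol; 17 2-(bromomethyl)acrylic acid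
Product: 18 C6 2-(bromomethyl)acrylate of 16
Conditions: DCC, DMAP (5 mol %), CH2Cl2, 0 °C
Reagents that add atoms: none
Why: Steglich esterification does not touch the C6–O bond, so the configuration is kept, and the low DMAP loading and temperature avoid displacement of the allylic bromide.

Step 8
Reactants: 18 acrylate ester
Product: 19 (5R)-3-(bromomethyl)-5-alkenylfuran-2(5H)-one (butenolide with C14 acetal and C8 acetonide)
Conditions: second-generation Grubbs catalyst (H2IMes)(PCy3)Cl2Ru=CHPh (5–10 mol %), CH2Cl2 (5 mM), 40 °C
Reagents that add atoms: none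
Why: Ring-closing metathesis starts at the only monosubstituted alkene (C7 vinyl) and closes the five-membered lactone onto the 1,1-disubstituted acrylate alkene; the trisubstituted alkenes are inert, and the neutral medium protects the acidic C6–H of the butenolide.

Step 9
Reactants: 19 butenolide acetonide
Product: 20 butenolide dialdehyde (6R,9S) with free C8 and C14 aldehydes
Conditions: H5IO6, EtOAc, 0 °C to rt; filtered and used at once
Reagents that add atoms: water (released from H5IO6), SMILES O
Why: One-flask hydrolysis of a terminal acetonide and glycol cleavage by periodic acid gives the C8 aldehyde with loss of the sacrificial carbon; the more labile enal acetal is hydrolysed at the same time, and the absence of base keeps C9 and C6 from epimerising.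

Step 10
Reactants: 20 butenolide dialdehyde
Product: 22 ten-membered 8-hydroxy germacranolide 15-O-TBDPS ether (6R,7R,8R,9S; same spatial arrangement as the target), via allylchromium 21 (not isolated)
Conditions: CrCl2 (10 equiv), DMF–THF, 1 mM, syringe-pump addition of 20, rt; aq work-up
Reagents that add atoms: none
Why: Divalent chromium reduces the allylic C13–Br bond in two one-electron steps to the allylchromium 21 (trivalent chromium), whose γ-carbon is C7 of the butenolide ring; 21 adds to the C8 aldehyde through a six-membered chair (Zimmerman–Traxler) transition state, so C7–C8 forms while the C7=C11 alkene moves to C11=C13 and the α-methylene-γ-lactone appears in the same event. The closest known reaction types are the intramolecular Nozaki–Hiyama–Kishi allylation of ω-formyl 2-(bromomethyl)acrylates used for ten-membered germacranolide rings, and the γ-selective chromium- or zinc-mediated addition of 3-(bromomethyl)furan-2(5H)-one to aldehydes. Only the ten-membered carbocycle is closed, by 10-exo-trig attack of C7 on the aldehyde carbon (SE2′ at the allylmetal), helped by the two trisubstituted alkenes that hold C3 cis to C6 and C2 cis to C9 and fold the chain into a U. C7 is controlled by C6: the bond forms on the butenolide face opposite the C5 alkenyl substituent, which gives the trans-fused lactone. C8 is controlled by the ring-locked allylmetal geometry (C6 trans to C13, as in an E-crotyl reagent), which in the chair with C9 equatorial gives the 7,8-anti relation, and polar Felkin–Anh attack anti to the C9 acetoxy group (8,9-anti) reinforces it as a matched pair. The step needs C8 over C14 chemoselectivity and cyclisation over oligomerisation: C8 is unconjugated and activated by the α-acetoxy group, attack on the conjugated C14 aldehyde would demand a nine-membered ring holding C1=C10 with its ring bonds trans, and millimolar concentration with slow addition suppresses intermolecular coupling.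

Step 11
Reactants: 22 8-hydroxy germacranolide
Product: 23 8-O-methacrylate 15-O-TBDPS ether (6R,7S,8R,9S)
Conditions: methacrylic anhydride, Et3N, DMAP (cat.), CH2Cl2, 0 °C to rt
Reagents that add atoms: methacrylic anhydride, SMILES C=C(C)C(=O)OC(=O)C(C)=C
Why: DMAP-catalysed acylation of the only free hydroxyl group proceeds with retention at C8, and prompt acylation forestalls acetate migration from C9 and translactonisation.

Step 12
Reactants: 23 silyl ether
Product: 24 target CNP0147326.13
Conditions: HF·pyridine, pyridine, THF, 0 °C to rt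
Reagents that add atoms: none
Why: Fluoride-mediated desilylation in a mildly acidic buffered medium frees C15–OH without touching the enal, the two esters or the α-methylene lactone, all of which are base-sensitive.

Compound list
1 | tert-butyl(diphenyl)(prop-2-yn-1-yloxy)silane | C#CCO[Si](c1ccccc1)(c1ccccc1)C(C)(C)C | starting material
2 | acrolein | C=CC=O | starting material
3 | ethyl{3-[(tert-butyldiphenylsilyl)oxy]prop-1-yn-1-yl}zinc | CC[Zn]C#CCO[Si](c1ccccc1)(c1ccccc1)C(C)(C)C | intermediate
4 | (3S)-6-[(tert-butyldiphenylsilyl)oxy]hex-1-en-4-yn-3-ol | C=C[C@H](O)C#CCO[Si](c1ccccc1)(c1ccccc1)C(C)(C)C | intermediate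
5 | sodium cyclic vinylalanate (Al bound to O6 and C4) | [Na+].C=C[C@@H]1O[Al-](OCCOC)(OCCOC)C(CO[Si](c2ccccc2)(c2ccccc2)C(C)(C)C)=C1 | intermediate
6 | (3S,4Z)-6-[(tert-butyldiphenylsilyl)oxy]-5-iodohexa-1,4-dien-3-ol | C=C[C@H](O)/C=C(\I)CO[Si](c1ccccc1)(c1ccccc1)C(C)(C)C | intermediate
7 | (triphenylphosphoranylidene)acetaldehyde | O=CC=P(c1ccccc1)(c1ccccc1)c1ccccc1 | starting material
8 | 2-bromo-2-(triphenylphosphoranylidene)acetaldehyde | O=CC(Br)=P(c1ccccc1)(c1ccccc1)c1ccccc1 | intermediate
9 | (2Z)-2-bromopenta-2,4-dienal | C=C/C=C(Br)/C=O | intermediate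
10 | (2Z)-2-bromo-1,1-dimethoxypenta-2,4-diene | C=C/C=C(Br)/C(OC)OC | intermediate
11 | (4R)-2,2-dimethyl-1,3-dioxolane-4-carbaldehyde | O=C[C@H]1COC(C)(C)O1 | starting material
12 | (1,1-dimethoxypenta-2,4-dien-2-yl)lithium, lithium cis to the vinyl group | C=C/C=C([Li])/C(OC)OC | intermediate
13 | lithium alkoxide of the 8,9-anti adduct (8R,9S) | C=C/C=C(/C(OC)OC)[C@H](O[Li])[C@H]1COC(C)(C)O1 | intermediate
14 | (1S,2E)-2-(dimethoxymethyl)-1-[(4R)-2,2-dimethyl-1,3-dioxolan-4-yl]penta-2,4-dien-1-yl acetate | C=C/C=C(/C(OC)OC)[C@H](OC(C)=O)[C@H]1COC(C)(C)O1 | intermediate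
15 | B-alkyl-9-BBN borane from 14 (boron on C3) | C(CB1C2CCCC1CCC2)/C=C(/C(OC)OC)[C@H](OC(C)=O)[C@H]1COC(C)(C)O1 | intermediate
16 | open-chain C6 alcohol (6S,8R,9S) | C=C[C@H](O)/C=C(/CO[Si](c1ccccc1)(c1ccccc1)C(C)(C)C)CC/C=C(/C(OC)OC)[C@H](OC(C)=O)[C@H]1COC(C)(C)O1 | intermediate
17 | 2-(bromomethyl)acrylic acid | C=C(CBr)C(=O)O | starting material
18 | C6 2-(bromomethyl)acrylate of 16 | C=C[C@H](OC(=O)C(=C)CBr)/C=C(/CO[Si](c1ccccc1)(c1ccccc1)C(C)(C)C)CC/C=C(/C(OC)OC)[C@H](OC(C)=O)[C@H]1COC(C)(C)O1 | intermediate
19 | (5R)-3-(bromomethyl)butenolide with C14 acetal and C8 acetonide | O=C1O[C@@H](C=C1CBr)/C=C(/CO[Si](c2ccccc2)(c2ccccc2)C(C)(C)C)CC/C=C(/C(OC)OC)[C@H](OC(C)=O)[C@H]1COC(C)(C)O1 | intermediate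
20 | butenolide dialdehyde (6R,9S) | O=C1O[C@@H](C=C1CBr)/C=C(/CO[Si](c2ccccc2)(c2ccccc2)C(C)(C)C)CC/C=C(/C=O)[C@H](OC(C)=O)C=O | intermediate
21 | allylchromium dichloride from 20 (chromium on C13) | O=C1O[C@@H](C=C1C[Cr](Cl)Cl)/C=C(/CO[Si](c2ccccc2)(c2ccccc2)C(C)(C)C)CC/C=C(/C=O)[C@H](OC(C)=O)C=O | intermediate
22 | 8-hydroxy germacranolide 15-O-TBDPS ether | O[C@@H]1[C@H]2C(=C)C(=O)O[C@@H]2/C=C(/CO[Si](c3ccccc3)(c3ccccc3)C(C)(C)C)CC/C=C(/C=O)[C@@H]1OC(C)=O | intermediate
23 | 8-O-methacrylate 15-O-TBDPS ether | C=C(C)C(=O)O[C@@H]1[C@H]2C(=C)C(=O)O[C@@H]2/C=C(/CO[Si](c3ccccc3)(c3ccccc3)C(C)(C)C)CC/C=C(/C=O)[C@@H]1OC(C)=O | intermediate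
24 | CNP0147326.13 | C=C(C)C(=O)O[C@@H]1[C@H]2C(=C)C(=O)O[C@@H]2/C=C(/CO)CC/C=C(/C=O)[C@@H]1OC(C)=O | target

Total step count: 12. Longest linear sequence: 10 (steps 3–12).

Steps most likely to fail

Step 10. The chain may oligomerise instead of closing, or the butenolide or the aldehyde may be attacked from the wrong face. The divalent chromium may also erode the α-acetoxy aldehyde, by reductive loss or 1,2-shift of the acetate, before closure. The fallback closes the same C7–C8 bond by a redox-neutral intramolecular allylboration. It sets out from 19. Base-free borylation of the primary allylic bromide (B2pin2, Pd2(dba)3 cat., THF, 50 °C) should give the allylboronate acetonide F1. This is done while C14 is still an acetal, so the C9 acetate is only a hindered, unactivated allylic ester. H5IO6 in dilute EtOAc unmasks both aldehydes to the boronate dialdehyde F2; partial cleavage of the pinacol ester to the more reactive boronic acid is harmless. F2 should close through the same chair transition state, with Sc(OTf)3 catalysis if slow, to the cyclic borate F3. Mild aqueous work-up frees the alcohol, and the route is rejoined at 22.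

Step 6. Zerovalent palladium may ionise the allylic C9 acetate, and the borane may suffer protodeboronation or β-hydride loss before transfer. The fallback changes the order of bond formation so that no allylic ester is present in the palladium step. It sets out from 6 and 10. Silylation of 6 (TESCl, imidazole, CH2Cl2) gives the triethylsilyl ether F4. Hydroboration of 10 with 9-BBN gives the bromoalkenyl borane F5, which couples at the more reactive alkenyl iodide of F4 under the conditions of step 6 to give the coupled alkenyl bromide F6. Treatment with t-BuLi gives the alkenyllithium F7, addition to 11 gives the lithium alkoxide F8, and Ac2O gives the silyl-protected acetate F9. Pyridine-buffered HF·pyridine at 0 °C removes only the triethylsilyl group, and the route is rejoined at 16.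

Step 5. Facial selectivity in the addition to the α,β-dialkoxy aldehyde may be poor, and part of the aldehyde may be lost by enolisation. The fallback sets C9 by reduction instead of by addition. It sets out from 13. Aqueous quench gives the C9-epimeric alcohols F10, and Dess–Martin oxidation gives the dienone F11. Chelation-controlled 1,2-reduction follows with Zn(BH4)2 (Et2O, −30 °C). Zinc bridges the ketone and dioxolane oxygens and hydride enters from the side of the C8–H, which should give the 8,9-anti alcohol F12. Ac2O and pyridine then return to 14.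

Further compounds
F1 | step 10 | allylboronate acetonide | O=C1O[C@@H](C=C1CB2OC(C)(C)C(C)(C)O2)/C=C(/CO[Si](c3ccccc3)(c3ccccc3)C(C)(C)C)CC/C=C(/C(OC)OC)[C@H](OC(C)=O)[C@H]1COC(C)(C)O1
F2 | step 10 | boronate dialdehyde | O=C1O[C@@H](C=C1CB2OC(C)(C)C(C)(C)O2)/C=C(/CO[Si](c3ccccc3)(c3ccccc3)C(C)(C)C)CC/C=C(/C=O)[C@H](OC(C)=O)C=O
F3 | step 10 | cyclic borate (8-O-pinacolboryl derivative of 22) | CC1(C)OB(O[C@@H]2[C@H]3C(=C)C(=O)O[C@@H]3/C=C(/CO[Si](c4ccccc4)(c4ccccc4)C(C)(C)C)CC/C=C(/C=O)[C@@H]2OC(C)=O)OC1(C)C
F4 | step 6 | triethylsilyl ether of 6 | C=C[C@H](O[Si](CC)(CC)CC)/C=C(\I)CO[Si](c1ccccc1)(c1ccccc1)C(C)(C)C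
F5 | step 6 | bromoalkenyl borane from 10 | C(CB1C2CCCC1CCC2)/C=C(Br)/C(OC)OC
F6 | step 6 | coupled alkenyl bromide | C=C[C@H](O[Si](CC)(CC)CC)/C=C(/CO[Si](c1ccccc1)(c1ccccc1)C(C)(C)C)CC/C=C(Br)/C(OC)OC
F7 | step 6 | alkenyllithium from F6 | C=C[C@H](O[Si](CC)(CC)CC)/C=C(/CO[Si](c1ccccc1)(c1ccccc1)C(C)(C)C)CC/C=C([Li])/C(OC)OC
F8 | step 6 | lithium alkoxide from F7 and 11 | C=C[C@H](O[Si](CC)(CC)CC)/C=C(/CO[Si](c1ccccc1)(c1ccccc1)C(C)(C)C)CC/C=C(/C(OC)OC)[C@H](O[Li])[C@H]1COC(C)(C)O1
F9 | step 6 | silyl-protected acetate (6-O-triethylsilyl ether of 16) | C=C[C@H](O[Si](CC)(CC)CC)/C=C(/CO[Si](c1ccccc1)(c1ccccc1)C(C)(C)C)CC/C=C(/C(OC)OC)[C@H](OC(C)=O)[C@H]1COC(C)(C)O1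
F10 | step 5 | C9-epimeric alcohols | C=C/C=C(/C(OC)OC)C(O)[C@H]1COC(C)(C)O1
F11 | step 5 | dienone | C=C/C=C(/C(OC)OC)C(=O)[C@H]1COC(C)(C)O1
F12 | step 5 | 8,9-anti alcohol (8R,9S) | C=C/C=C(/C(OC)OC)[C@H](O)[C@H]1COC(C)(C)O1
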